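Time misled me at the first reading.

| setting | oak | cedar | larch | maple |
|---|---|---|---|---|
| substrate | 0.250 M | 0.750 M | 0.250 M | 0.0830 M |
| target |  |  | 0.120 M |  |
| time |  |  |  | 27 min |

- oak run (time / min: [target] / M): 3.4: 0.031; 6.8: 0.068; 10: 0.083; 14: 0.109; 17: 0.125; 20: 0.133; 24: 0.141; 27: 0.148
- cedar run (time / min: [target] / M): 3.4: 0.184; 6.8: 0.251; 10: 0.279; 14: 0.319; 17: 0.336; 20: 0.353; 24: 0.370; 27: 0.379
- larch run (time / min: [target] / M): 3.4: 0.313; 6.8: 0.313; 10: 0.319; 14: 0.331; 17: 0.332; 20: 0.334; 24: 0.339; 27: 0.340

(scatter of a reading: 0.004 M)

1. reaction order in [substrate] at the outset, round the charge of the oak run, defined at two percent of the substrate turned into target (one fixed amount of target, the same in the runs compared)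
2. target in the maple run at 27 min, as a share of the substrate charged

- Overall: substrate -> target.
- Constant volume, constant temperature.
- An order is taken over about fifteen percent of the charge, up and down.

At 3.4 min the oak run had made 12.4% of its charge and the cedar run 24.5%, a higher share. So the logarithm of the amounts made, over the logarithm of the charges, gave an order of 1.62 at equal time.

But the larch run, with the oak charge plus added target, had made 77.2% of its charge by then, more than the oak run. So a comparison at equal time mixed substrate with target already made.

I therefore divided one rate by another at one fixed amount of target, so that time dropped out. I took the logarithm of that ratio over the charge lever, 1.10, the logarithm of the cedar charge over the oak charge. The oak run's first reading already stood past two percent, so no oak reading stood at that amount. The cedar run held more target at that reading than the oak run, so I committed only to an order below 1.62.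

The forecast gave 0.5 and 71%, with this ground: “At 2% conversion, the promoted term is small”.

The flask gave 0.83 and 64.3%.

    substrate → intermediate (0.2724 min⁻¹)
    intermediate → target (0.04722 min⁻¹)
    substrate + target → 2 target (5.478 L mol⁻¹ min⁻¹)
    2 substrate → homo dimer (0.3588 L mol⁻¹ min⁻¹)

At the fixed amount, the cedar run went 2.5 times as fast as the oak run, and the logarithm of that ratio over the lever gives 0.830 between those two charges. The step from substrate and target to 2 target, autocatalysis, raises the order, which falls to 0.57 with that step taken away. The same rule serves the larch run. With the oak charge and the same amount made, the larch run held 25.0 times the oak run's target and went 23 times as fast, an apparent order in target of 0.978.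

All runs stem from a simulated flask with constants of no real substance, noise included.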